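**Retrosynthetic overview**
1. Target 7 ⇒ dichloride 5: both allyl groups are put on last by a double Suzuki–Miyaura allylation, so no competing alkene is present earlier.
2. 5 ⇒ aryl bromide 3 + boronic acid 4: Suzuki biaryl coupling at C–Br, leaving both C–Cl bonds.
3. 3 ⇒ (+)-β-eudesmol 1 + 2-bromo-4-chlorophenol 2: visible-light Markovnikov hydroaryloxylation of the C4=C15 alkene forms the key tertiary C4–O(aryl) bond and sets C4 under control of the decalin.
4. Ring order: no ring is built. The trans-decalin with C5, C7 and C10 is bought in 1; aryl ring A is attached in step 1 and ring B in step 2.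

Assumption: (+)-β-eudesmol (natural isolate) is taken as the purchasable chiral starting material; the target is read as the 4α-aryloxy, 4β-methyl (cryptomeridiol-type, 4R,5R,7R,10R) ether at the 2-OH of honokiol.

**Step 1**
Reactants: 1 (+)-β-eudesmol; 2 2-bromo-4-chlorophenol
Product: 3 (4R,5R,7R,10R)-4-(2-bromo-4-chlorophenoxy)eudesman-11-ol
Conditions: 2 (3 equiv), Co(II) complex of N,N'-bis(3,5-di-tert-butylsalicylidene)-2,2-dimethylpropane-1,3-diamine (achiral, 5 mol%), 4CzIPN (2 mol%), 2,4,6-collidinium triflate (20 mol%), CH2Cl2, 450 nm LEDs, 25 °C, Ar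
Reagents that add atoms: none
Why: Proposed new method: a photoredox/Co(salen)/Brønsted-acid hydroaryloxylation by metal-hydride H-atom transfer and radical-polar crossover, in which photoreduced Co(I) is protonated to Co(III)–H, this transfers H• to the C15 methylene of 1 to give the tertiary C4 radical, Co(II) capture and photo-oxidation give a cation-like tertiary alkyl–Co(IV), and the acidic, oxidation-resistant phenol 2 traps it on the equatorial α-face, anti to the axial C10 methyl, to set C4 as 4α-OAr/4β-Me (4R); the closest known reactions are the photoredox/cobalt Markovnikov hydroalkoxylation of unactivated alkenes with aliphatic alcohols and the Co(salen)-catalysed cycloetherification of alkenyl phenols, neither shown for intermolecular addition of a hindered ortho-halophenol to a terpenoid exocyclic alkene to make a fully substituted alkyl aryl ether.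

**Step 2**
Reactants: 3 (4R,5R,7R,10R)-4-(2-bromo-4-chlorophenoxy)eudesman-11-ol; 4 (3-chloro-4-hydroxyphenyl)boronic acid
Product: 5 (4R,5R,7R,10R)-4-[(3',5-dichloro-4'-hydroxy-[1,1'-biphenyl]-2-yl)oxy]eudesman-11-ol
Conditions: 4 (1.5 equiv), Pd(dppf)Cl2·CH2Cl2 (5 mol%), K2CO3 (3 equiv), 1,4-dioxane/H2O 4:1, 85 °C
Reagents that add atoms: none
Why: Suzuki–Miyaura coupling in which Pd(dppf) inserts into the C–Br bond and leaves both aryl C–Cl bonds, the free phenol and the tertiary alcohol alone; no stereocentre is touched.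

**Step 3**
Reactants: 5 (4R,5R,7R,10R)-4-[(3',5-dichloro-4'-hydroxy-[1,1'-biphenyl]-2-yl)oxy]eudesman-11-ol
Product: 7 (4R,5R,7R,10R)-4-[(3',5-diallyl-4'-hydroxy-[1,1'-biphenyl]-2-yl)oxy]eudesman-11-ol (target), via ring-A monoallyl aryl chloride 6 (not isolated)
Conditions: allylB(pin) (4 equiv), XPhos Pd G3 (8 mol%), K3PO4 (6 equiv), THF/H2O 5:1, 65 °C
Reagents that add atoms: allylboronic acid pinacol ester, C=CCB1OC(C)(C)C(C)(C)O1
Why: Double Suzuki–Miyaura allylation of aryl chlorides with a dialkylbiarylphosphine palladium catalyst, in which the neutral ring-A chloride reacts first and the chloride ortho to the phenoxide second; no stereocentre is touched.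

**Compound list**
1 | (+)-β-eudesmol, (5S,7R,10R)-eudesm-4(15)-en-11-ol; trans-decalin, 10β-Me, 5α-H, 7β-(2-hydroxypropan-2-yl) | C=C1CCC[C@]2(C)CC[C@@H](C(C)(C)O)C[C@H]21 | starting material
2 | 2-bromo-4-chlorophenol | Oc1ccc(Cl)cc1Br | starting material
3 | (4R,5R,7R,10R)-4-(2-bromo-4-chlorophenoxy)eudesman-11-ol; 4α-aryloxy, 4β-methyl | Clc1ccc(O[C@]2(C)CCC[C@]3(C)CC[C@@H](C(C)(C)O)C[C@H]32)c(Br)c1 | intermediate
4 | (3-chloro-4-hydroxyphenyl)boronic acid | OB(O)c1ccc(O)c(Cl)c1 | starting material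
5 | (4R,5R,7R,10R)-4-[(3',5-dichloro-4'-hydroxy-[1,1'-biphenyl]-2-yl)oxy]eudesman-11-ol | Clc1ccc(O[C@]2(C)CCC[C@]3(C)CC[C@@H](C(C)(C)O)C[C@H]32)c(-c2ccc(O)c(Cl)c2)c1 | intermediate
6 | (4R,5R,7R,10R)-4-[(5-allyl-3'-chloro-4'-hydroxy-[1,1'-biphenyl]-2-yl)oxy]eudesman-11-ol, not isolated | C=CCc1ccc(O[C@]2(C)CCC[C@]3(C)CC[C@@H](C(C)(C)O)C[C@H]32)c(-c2ccc(O)c(Cl)c2)c1 | intermediate
7 | (4R,5R,7R,10R)-4-[(3',5-diallyl-4'-hydroxy-[1,1'-biphenyl]-2-yl)oxy]eudesman-11-ol, CNP0219722.1 | C=CCc1ccc(O[C@]2(C)CCC[C@]3(C)CC[C@@H](C(C)(C)O)C[C@H]32)c(-c2ccc(O)c(CC=C)c2)c1 | target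

**Totals**
Total step count: 3. Longest linear sequence: 3 steps (1 → 3 → 5 → 7).

**Steps most likely to fail, with fallbacks**

Step 1 (proposed new step). Risks:
- the cation-like C4 centre may eliminate to α-/γ-eudesmol or undergo a 1,2-hydride shift from C5;
- capture by the weakly nucleophilic phenol may be slow;
- some 4-epimer or C-alkylated phenol may form.

Fallback with known chemistry, setting out from 1 and coming back at 3; it forms the aryl–O bond instead of the C4–O bond. Compound 1 is silylated at the C11 hydroxyl (TESOTf, 2,6-lutidine, CH2Cl2, 0 °C) to give 11-O-triethylsilyl-β-eudesmol F1. Oxymercuration–demercuration (Hg(OAc)2, THF/H2O, then NaBH4/NaOH) adds water in the Markovnikov sense from the equatorial face and gives cryptomeridiol 11-triethylsilyl ether F2, which fixes C4. The sodium alkoxide of F2 (NaH, toluene) is O-arylated without metal by (2-bromo-4-chlorophenyl)(2,4,6-trimethoxyphenyl)iodonium tosylate F3, made in one pot from 2-bromo-4-chloro-1-iodobenzene, mCPBA, TsOH·H2O and 1,3,5-trimethoxybenzene. This gives 4-O-(2-bromo-4-chlorophenyl)cryptomeridiol 11-triethylsilyl ether F4, and TBAF in THF removes the silyl group to give 3.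

Step 3. Risks:
- oxidative addition into the chloride ortho to the phenoxide may be slow;
- the allyl groups may isomerise to propenyl under Pd–H.

Fallback setting out from 3 and coming back at 7; the ring-B allyl group is brought in by a Claisen rearrangement instead of a cross-coupling. Compound 3 is coupled with 4-hydroxyphenylboronic acid (Pd(dppf)Cl2, K2CO3, dioxane/H2O) to give (4R,5R,7R,10R)-4-[(5-chloro-4'-hydroxy-[1,1'-biphenyl]-2-yl)oxy]eudesman-11-ol F6. Its single, neutral aryl chloride is allylated (allylB(pin), XPhos Pd G3, K3PO4) to give (4R,5R,7R,10R)-4-[(5-allyl-4'-hydroxy-[1,1'-biphenyl]-2-yl)oxy]eudesman-11-ol F7. O-Allylation (allyl bromide, K2CO3, acetone) gives (4R,5R,7R,10R)-4-[(5-allyl-4'-allyloxy-[1,1'-biphenyl]-2-yl)oxy]eudesman-11-ol F8. An aromatic Claisen rearrangement (N,N-diethylaniline, 190 °C) moves the allyl group to C3', the two ortho positions being equivalent, and gives 7.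

Step 2. Risks:
- oxidative addition into the C–Br bond next to the bulky tertiary alkoxy group may be slow;
- the electron-rich boronic acid 4 may protodeboronate.

Fallback setting out from 3 and coming back at 5; the polarity of the coupling is reversed so that no palladium insertion is needed at the hindered carbon. Compound 3 is treated with n-BuLi (2.2 equiv, THF, −78 °C; the first equivalent only deprotonates the C11–OH). The aryllithium is quenched with 2-isopropoxy-4,4,5,5-tetramethyl-1,3,2-dioxaborolane to give (4R,5R,7R,10R)-4-[4-chloro-2-(4,4,5,5-tetramethyl-1,3,2-dioxaborolan-2-yl)phenoxy]eudesman-11-ol F5. F5 is coupled with commercial 4-bromo-2-chlorophenol (Pd(PPh3)4, K2CO3, dioxane/H2O, 80 °C) to give 5.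

**Further compounds**
F1 | step 1 | 11-O-triethylsilyl-β-eudesmol | C=C1CCC[C@]2(C)CC[C@@H](C(C)(C)O[Si](CC)(CC)CC)C[C@H]21
F2 | step 1 | cryptomeridiol 11-triethylsilyl ether, (4R,5R,7R,10R), 4α-OH | O[C@]1(C)CCC[C@]2(C)CC[C@@H](C(C)(C)O[Si](CC)(CC)CC)C[C@H]21
F3 | step 1 | (2-bromo-4-chlorophenyl)(2,4,6-trimethoxyphenyl)iodonium tosylate | COc1cc(OC)c([I+]c2ccc(Cl)cc2Br)c(OC)c1.Cc1ccc(S(=O)(=O)[O-])cc1
F4 | step 1 | 4-O-(2-bromo-4-chlorophenyl)cryptomeridiol 11-triethylsilyl ether | Clc1ccc(O[C@]2(C)CCC[C@]3(C)CC[C@@H](C(C)(C)O[Si](CC)(CC)CC)C[C@H]32)c(Br)c1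
F5 | step 2 | (4R,5R,7R,10R)-4-[4-chloro-2-(4,4,5,5-tetramethyl-1,3,2-dioxaborolan-2-yl)phenoxy]eudesman-11-ol | CC1(C)OB(OC1(C)C)c1cc(Cl)ccc1O[C@]1(C)CCC[C@]2(C)CC[C@@H](C(C)(C)O)C[C@H]21
F6 | step 3 | (4R,5R,7R,10R)-4-[(5-chloro-4'-hydroxy-[1,1'-biphenyl]-2-yl)oxy]eudesman-11-ol | Clc1ccc(O[C@]2(C)CCC[C@]3(C)CC[C@@H](C(C)(C)O)C[C@H]32)c(-c2ccc(O)cc2)c1
F7 | step 3 | (4R,5R,7R,10R)-4-[(5-allyl-4'-hydroxy-[1,1'-biphenyl]-2-yl)oxy]eudesman-11-ol | C=CCc1ccc(O[C@]2(C)CCC[C@]3(C)CC[C@@H](C(C)(C)O)C[C@H]32)c(-c2ccc(O)cc2)c1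
F8 | step 3 | (4R,5R,7R,10R)-4-[(5-allyl-4'-allyloxy-[1,1'-biphenyl]-2-yl)oxy]eudesman-11-ol | C=CCOc1ccc(-c2cc(CC=C)ccc2O[C@]2(C)CCC[C@]3(C)CC[C@@H](C(C)(C)O)C[C@H]32)cc1
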